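Begin with the easy step: each table tells you how much free monomer is still there, so work with the fraction left and not with the fraction made. Here are the flasks, the runs and the questions.

| flask | free monomer | transfer agent | protic impurity | initiator | temperature | remark | time |
|---|---|---|---|---|---|---|---|
| Thursday's | 1.4 M | 0.030 M | 0.50 M | 10 mM | 84 °C | run made earlier |  |
| Wednesday's | 2.2 M | 0.030 M | 0.50 M | 10 mM | 93 °C | run made earlier |  |
| Monday's | 1 M | 0.015 M | 0.50 M | 10 mM | 84 °C | run made earlier |  |
| theta | 1.0 M | 0.0300 M | 0.500 M | 10 mM | 80 °C |  | 3.0 h |
| alpha | 1.0 M | 0.0300 M | 0.500 M | 10 mM | 88 °C |  | 3.0 h |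
| epsilon | 1.0 M | 0.0300 M | 0.500 M | 10 mM | 96 °C |  | 3.0 h |

- Thursday's (time / h: over-reaction product / %, free monomer / %, monomer in chains / %): 0.500: 0, 89, 4; 1.00: 7, 75, 12; 1.50: 13, 61, 15; 2.00: 22, 51, 14; 2.50: 32, 41, 15; 3.00: 39, 36, 13
- Wednesday's (time / min: over-reaction product / %, free monomer / %, monomer in chains / %): 8.00: 0, 92, 4; 12.0: 1, 91, 3; 20.0: 6, 84, 8; 30.0: 7, 74, 9; 60.0: 29, 50, 10; 90.0: 42, 39, 9
- Monday's (time / h: over-reaction product / %, free monomer / %, monomer in chains / %): 0.250: 0, 94, 1; 0.833: 4, 80, 8; 1.33: 9, 70, 12; 2.00: 22, 53, 14; 3.00: 40, 34, 14

(scatter of a reading: 1.5 percentage points)

- the numbers in the tables scatter by 1.5 percentage points (one standard deviation)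

* which of these there is most of at the end, counted by the free monomer in it, theta (free monomer / over-reaction product / monomer in chains)
* which of these there is most of at the end, counted by the free monomer in it, alpha (free monomer / over-reaction product / monomer in chains)
* which of these there is most of at the end, counted by the free monomer in it, epsilon (free monomer / over-reaction product / monomer in chains)
* how much there is at the end of the one of these that leads, in percent of the free monomer charged: theta
* how much there is at the end of the one of these that leads, in percent of the free monomer charged: alpha
* how much there is at the end of the one of these that leads, in percent of the free monomer charged: epsilon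

Take two readings of one run, divide the earlier fraction left by the later, take the natural logarithm and divide by the time between. Call this the fraction-left rate r. The charge cancels in it, since [free monomer] stands above and below.

Take the main step first, free monomer going into chains. If it behaves as a pseudo-first-order decay, r stays constant. Thursday's run gives 0.386 /h and then 0.348 /h, so for Thursday's run at 84 °C you can believe that. Wednesday's run at 93 °C gives 0.784 /h and then 0.497 /h, a later r smaller than the earlier one. With a scatter of 1.5 percentage points on each reading this is a reading and not a proof, but I carry it: the late r, which is r from the last window of Wednesday's run.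

I assume epsilon, at 96 °C, follows Wednesday's course up to 90.0 min. With the early r kept, my reckoning puts epsilon at 12.0% free monomer at the end, and with the late r at 18.5%. I take the second, though Wednesday's charge differs from epsilon's.

Now add the next step, chains going on to over-reaction product. In my reckoning it leaves r alone, and I hold back what stands in chains, 9% on Wednesday, so my figure for over-reaction product in epsilon is 72.5%. Then add the rest: Wednesday's last row lacks 10.0%, which brings my figure for epsilon to 62.5%.

For the leaders, Thursday's run ends with over-reaction product at 39% and free monomer at 36%. So I expect free monomer to lead in the cooler theta and over-reaction product in alpha and epsilon.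

The forecast says “Free monomer decays roughly first order”. It names free monomer at 47% for theta, over-reaction product at 53% for alpha and over-reaction product at 72% for epsilon, with free monomer at 8 % in epsilon, where my reckoning has 18.5%.

The flask gives free monomer at 48.6% in theta, over-reaction product at 44.9% in alpha, and over-reaction product at 54.1% in epsilon, where free monomer stands at 19.0%.

    free monomer + initiator → living end + monomer in chains (k = 0.660 /M/h, Ea = 98.0 kJ/mol)
    free monomer + living end → monomer in chains + living end, rate k2*[living end]*[free monomer] (k = 45.0 /M/h, Ea = 52.0 kJ/mol)
    living end + transfer agent → dead chain (kL = 7.50 /M/h, Ea = 73.0 kJ/mol)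
    living end → dead end (k = 0.0130 /h, Ea = 129 kJ/mol)
    protic impurity + free monomer → quenched substrate (k = 0.130 /M/h, Ea = 96.0 kJ/mol)
    monomer in chains → over-reaction product (k = 0.740 /h, Ea = 114 kJ/mol)
    (constants at 80 °C)

Reckon alpha the same way: from 1.50 h to the end its r is 0.402 /h, less than Wednesday's late 0.497 /h, and at the end the step from protic impurity and free monomer to quenched substrate has a half-life of 8.3 h, a rate of 0.0835 /h, smaller than that r, with quenched substrate at 18.9%. Over its whole 3.0 h alpha has r of 0.404 /h, and the neighbour of alpha charged with 0.12 M of transfer agent has 0.230 /h, less than alpha, and ends with free monomer at 50.1% ahead of over-reaction product at 26.3%.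

The numbers in the tables come from a simulation with constants of no real substance, noise included.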